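**Plan**

- Retrosynthesis: the galloyl ester C–O bond at O3 is cut first. Then, in both flavan units at once, the O1–C2 and C2–H bonds (cyclic hemiketal of an aryl ketone, reduced by hydride) and the C1'–C2 bond (ring B aryllithium plus an acyl group). The C2'–C2' biaryl bond is cut last.
- Enabling feature: C2 of each unit is bonded both to the pyran oxygen O1 and to C1' of ring B, so it is a masked aryl ketone carbon. C1' lies ortho to the biaryl bond and meta to the nearest ring B oxygen, which is where bromine sits when 5-bromo-1,2,3-tris(benzyloxy)benzene is dimerised through C4.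
- Forward: two molecules of the ring B bromide are homocoupled to the 2,2'-dibromobiphenyl; ring A is joined to the C4–C3–C2 chain by opening methyl (R)-glycidate; the dilithiobiphenyl is acylated by two molecules of the Weinreb amide; both pyran rings (ring C) then close together by reductive etherification; desilylation, one galloylation and hydrogenolysis finish the route.
- Stereochemistry: C3 of both units comes from methyl (R)-glycidate. C2 is set by hydride delivery anti to the pseudoaxial 3-silyloxy group (2,3-cis, 2R). The R axis is secured by separating the two atropisomeric diketones formed from the racemic dibromide and the enantiopure amide.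

Key step: step 9

Assumption: natural theasinensin B has the R biaryl axis, which the SMILES string cannot express; the route aims at this atropisomer and all SMILES strings below leave the axis unspecified.

**Route**

Step 1
Reactants: 1 5-bromo-1,2,3-trimethoxybenzene
Product: 2 5-bromobenzene-1,2,3-triol
Conditions: BBr3, CH2Cl2, −78 °C → rt; then H2O
Reagents that add atoms: none
Why: Lewis-acid cleavage of aryl methyl ethers (BBr3 demethylation) frees the three phenols without touching the aryl bromide, so that hydrogenolysable benzyl groups can take the place of the methyl groups.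

Step 2
Reactants: 2 5-bromobenzene-1,2,3-triol
Product: 3 5-bromo-1,2,3-tris(benzyloxy)benzene
Conditions: BnBr (3.3 equiv), K2CO3, DMF, 60 °C, N2
Reagents that add atoms: benzyl bromide, BrCc1ccccc1
Why: Williamson etherification of the three phenoxides, run under nitrogen because pyrogallol anions are air-sensitive, should give the tribenzyl ether cleanly.

Step 3
Reactants: 3 5-bromo-1,2,3-tris(benzyloxy)benzene (two molecules per molecule of product)
Product: 5 rac-2,2'-dibromo-4,4',5,5',6,6'-hexakis(benzyloxy)biphenyl, via [6-bromo-2,3,4-tris(benzyloxy)phenyl]lithium 4 (not isolated)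
Conditions: LiN(i-Pr)2 (1.1 equiv per arene), THF, −78 °C; then anhydrous CuCl2 (1.2 equiv per arene), −78 °C → rt
Reagents that add atoms: second molecule of 3, 5-bromo-1,2,3-tris(benzyloxy)benzene, Brc1cc(OCc2ccccc2)c(OCc2ccccc2)c(OCc2ccccc2)c1
Why: Directed ortho-lithiation at one of the two equivalent ring C–H positions flanked by Br and OBn, followed by CuCl2-mediated oxidative homocoupling of two molecules of the aryllithium (a known entry to tetra-ortho-substituted 2,2'-dihalobiphenyls), joins the rings through the carbon between Br and O and so places both bromines ortho to the axis and meta to the nearest oxygen, the pattern of C1' in the target that bromination of a preformed hexaoxygenated biphenyl would not give.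

Step 4
Reactants: 6 phloroglucinol
Product: 7 3,5-bis(benzyloxy)phenol
Conditions: BnBr (2 equiv), K2CO3, DMF, rt
Reagents that add atoms: benzyl bromide, BrCc1ccccc1
Why: Statistical Williamson etherification of a cheap triphenol is a known preparation of the dibenzyl ether, the mono- and tri-ethers and C-benzylated material being removed by chromatography.

Step 5
Reactants: 7 3,5-bis(benzyloxy)phenol
Product: 8 1,3-bis(benzyloxy)-5-(methoxymethoxy)benzene
Conditions: NaH, MOMCl, DMF, 0 °C
Reagents that add atoms: chloromethyl methyl ether, COCCl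
Why: O-Alkylation of the sodium phenoxide installs an acetal that later directs lithiation, survives organolithium reagents and is the one ring A protecting group that mild acid removes.

Step 6
Reactants: 8 1,3-bis(benzyloxy)-5-(methoxymethoxy)benzene; 9 methyl (R)-glycidate
Product: 12 methyl (2R)-3-[2,4-bis(benzyloxy)-6-(methoxymethoxy)phenyl]-2-hydroxypropanoate, via aryllithium 10 (not isolated), via arylmagnesium bromide 11 (not isolated)
Conditions: n-BuLi, THF, 0 °C; MgBr2·OEt2, −20 °C; then 9, CuBr·SMe2 (10 mol %), −40 → −20 °C; aq. NH4Cl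
Reagents that add atoms: none
Why: MOM-directed ortho-lithiation (the acetal oxygen is the strongest director, so metalation should occur between OMOM and OBn), transmetalation and copper-catalysed SN2 opening of the epoxide at its CH2 terminus, the known route from glycidic esters to 3-aryl-2-hydroxypropanoates, leave the glycidate stereocentre untouched, so the carbinol carbon of 12 (later C3 of the flavan) is R.

Step 7
Reactants: 12 methyl (2R)-3-[2,4-bis(benzyloxy)-6-(methoxymethoxy)phenyl]-2-hydroxypropanoate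
Product: 13 methyl (2R)-3-[2,4-bis(benzyloxy)-6-(methoxymethoxy)phenyl]-2-(tert-butyldimethylsilyloxy)propanoate
Conditions: TBSCl, imidazole, DMF, rt
Reagents that add atoms: tert-butyldimethylsilyl chloride, CC(C)(C)[Si](C)(C)Cl
Why: Standard silylation of the secondary alcohol gives a bulky, non-chelating ether that withstands aryllithium reagents and later steers the hydride addition.

Step 8
Reactants: 13 methyl (2R)-3-[2,4-bis(benzyloxy)-6-(methoxymethoxy)phenyl]-2-(tert-butyldimethylsilyloxy)propanoate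
Product: 14 (2R)-3-[2,4-bis(benzyloxy)-6-(methoxymethoxy)phenyl]-2-(tert-butyldimethylsilyloxy)-N-methoxy-N-methylpropanamide
Conditions: MeNH(OMe)·HCl, i-PrMgCl, THF, −20 → 0 °C; aq. NH4Cl
Reagents that add atoms: N,O-dimethylhydroxylamine hydrochloride, CNOC.Cl
Why: Aminolysis of the ester by the chloromagnesium amide of N,O-dimethylhydroxylamine is a standard ester-to-Weinreb-amide conversion that should not epimerise an α-silyloxy ester at this temperature.

Step 9
Reactants: 5 rac-2,2'-dibromo-4,4',5,5',6,6'-hexakis(benzyloxy)biphenyl; 14 (2R)-3-[2,4-bis(benzyloxy)-6-(methoxymethoxy)phenyl]-2-(tert-butyldimethylsilyloxy)-N-methoxy-N-methylpropanamide (two molecules per molecule of 5)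
Product: 17 (aR)-2,2'-bis{(2R)-3-[2,4-bis(benzyloxy)-6-(methoxymethoxy)phenyl]-2-(tert-butyldimethylsilyloxy)propanoyl}-4,4',5,5',6,6'-hexakis(benzyloxy)biphenyl, via 2,2'-dilithiobiphenyl 15 (not isolated), via dilithium bis(hemiaminal alkoxide) 16 (not isolated)
Conditions: t-BuLi (4.1 equiv), THF, −78 °C; then 14 (2.4 equiv), −78 → −30 °C; aq. NH4Cl; chromatographic separation of the atropisomeric diastereomers
Reagents that add atoms: second molecule of 14, (2R)-3-[2,4-bis(benzyloxy)-6-(methoxymethoxy)phenyl]-2-(tert-butyldimethylsilyloxy)-N-methoxy-N-methylpropanamide, CON(C)C(=O)[C@H](O[Si](C)(C)C(C)(C)C)Cc1c(OCOC)cc(OCc2ccccc2)cc1OCc1ccccc1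
Why: Two bromine–lithium exchanges with t-BuLi (the second equivalent at each site destroys t-BuBr) give dilithiobiphenyl 15, whose two aryl carbanions each add to the carbonyl group of one molecule of 14; the closest known reaction type is the Weinreb ketone synthesis with aryllithiums. Each adduct is held as a five-membered lithium chelate between the alkoxide and the N-methoxy oxygen (16), so the ketone is released only on protonation; this secures single addition at each acyl group and keeps the neighbouring aryllithium from attacking a free ketone to close a fluorenol. No ring closes and no carbon stereocentre is created: the two silyloxy-bearing centres come unchanged from 14, because the chelated adduct cannot enolise before the cold quench. The chemoselectivity needed (exchange and addition faster than metalation of benzylic or MOM C–H bonds, and no α-deprotonation of the amide) rests on working at −78 °C with a weakly basic aryllithium. Because 5 is racemic about its axis, the enantiopure amide converts it into two atropisomeric diastereomers of the diketone, aR and aS, which should be separable on silica; the aR isomer 17 is carried on, its axis to be confirmed by circular dichroism and by correlation with the natural product after step 13.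

Step 10
Reactants: 17 (aR)-2,2'-bis{(2R)-3-[2,4-bis(benzyloxy)-6-(methoxymethoxy)phenyl]-2-(tert-butyldimethylsilyloxy)propanoyl}-4,4',5,5',6,6'-hexakis(benzyloxy)biphenyl
Product: 20 (aR)-2,2'-bis[(2R,3R)-5,7-bis(benzyloxy)-3-(tert-butyldimethylsilyloxy)chroman-2-yl]-4,4',5,5',6,6'-hexakis(benzyloxy)biphenyl, via bis(phenol) diketone 18 (not isolated), via bis(2-hydroxychroman) hemiketal 19 (not isolated)
Conditions: CF3CO2H, Et3SiH (excess), CH2Cl2, 0 °C
Reagents that add atoms: none
Why: In this acid-triggered reductive etherification (ionic hydrogenation, as used for C-aryl glycosides) CF3CO2H cleaves the two aryl MOM ethers, each freed ring A phenol closes onto its ketone (6-exo-trig) to the 2-hydroxychroman, ionisation gives a 2-aryl oxocarbenium ion whose 3-silyloxy group lies pseudoaxial to avoid allylic strain with ring B, and Et3SiH adds hydride axially on the face anti to that group, so that H2 ends trans and the aryl group cis to O3 (2R from 3R), while the silane also reduces the methoxymethyl cation and thus protects ring A from alkylation.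

Step 11
Reactants: 20 (aR)-2,2'-bis[(2R,3R)-5,7-bis(benzyloxy)-3-(tert-butyldimethylsilyloxy)chroman-2-yl]-4,4',5,5',6,6'-hexakis(benzyloxy)biphenyl
Product: 21 (aR)-2,2'-bis[(2R,3R)-5,7-bis(benzyloxy)-3-hydroxychroman-2-yl]-4,4',5,5',6,6'-hexakis(benzyloxy)biphenyl
Conditions: Bu4NF, AcOH, THF, rt
Reagents that add atoms: none
Why: Fluoride-mediated desilylation frees both axial 3-hydroxy groups and leaves the ten benzyl ethers and all stereocentres untouched.

Step 12
Reactants: 21 (aR)-2,2'-bis[(2R,3R)-5,7-bis(benzyloxy)-3-hydroxychroman-2-yl]-4,4',5,5',6,6'-hexakis(benzyloxy)biphenyl; 22 3,4,5-tris(benzyloxy)benzoic acid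
Product: 23 mono[3,4,5-tris(benzyloxy)benzoate] of 21 at one O3 (trideca-O-benzyl theasinensin B)
Conditions: 22 (1.0 equiv), DCC, DMAP, CH2Cl2, 0 °C → rt
Reagents that add atoms: none
Why: Steglich esterification of one of the two homotopic 3-hydroxy groups of the C2-symmetric diol with limiting acid should favour the single possible monoester, recovered 21 being recycled and the diester removed by chromatography.

Step 13
Reactants: 23 mono[3,4,5-tris(benzyloxy)benzoate] of 21
Product: 24 theasinensin B
Conditions: H2 (1 atm), Pd(OH)2/C, THF–MeOH, rt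
Reagents that add atoms: none
Why: Catalytic hydrogenolysis of the thirteen benzyl ethers under neutral conditions should leave the gallate ester, the chroman C–O bonds, the four stereocentres and the biaryl axis unchanged.

**Compound list**

1 | 5-bromo-1,2,3-trimethoxybenzene | COc1cc(Br)cc(OC)c1OC | starting material
2 | 5-bromobenzene-1,2,3-triol | Oc1cc(Br)cc(O)c1O | intermediate
3 | 5-bromo-1,2,3-tris(benzyloxy)benzene | Brc1cc(OCc2ccccc2)c(OCc2ccccc2)c(OCc2ccccc2)c1 | intermediate
4 | [6-bromo-2,3,4-tris(benzyloxy)phenyl]lithium | [Li]c1c(Br)cc(OCc2ccccc2)c(OCc2ccccc2)c1OCc1ccccc1 | intermediate (not isolated)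
5 | rac-2,2'-dibromo-4,4',5,5',6,6'-hexakis(benzyloxy)biphenyl (racemic about the axis) | Brc1cc(OCc2ccccc2)c(OCc2ccccc2)c(OCc2ccccc2)c1-c1c(Br)cc(OCc2ccccc2)c(OCc2ccccc2)c1OCc1ccccc1 | intermediate
6 | phloroglucinol | Oc1cc(O)cc(O)c1 | starting material
7 | 3,5-bis(benzyloxy)phenol | Oc1cc(OCc2ccccc2)cc(OCc2ccccc2)c1 | intermediate
8 | 1,3-bis(benzyloxy)-5-(methoxymethoxy)benzene | COCOc1cc(OCc2ccccc2)cc(OCc2ccccc2)c1 | intermediate
9 | methyl (R)-glycidate | COC(=O)[C@H]1CO1 | starting material
10 | [2,4-bis(benzyloxy)-6-(methoxymethoxy)phenyl]lithium | [Li]c1c(OCOC)cc(OCc2ccccc2)cc1OCc1ccccc1 | intermediate (not isolated)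
11 | [2,4-bis(benzyloxy)-6-(methoxymethoxy)phenyl]magnesium bromide | Br[Mg]c1c(OCOC)cc(OCc2ccccc2)cc1OCc1ccccc1 | intermediate (not isolated)
12 | methyl (2R)-3-[2,4-bis(benzyloxy)-6-(methoxymethoxy)phenyl]-2-hydroxypropanoate | COC(=O)[C@H](O)Cc1c(OCOC)cc(OCc2ccccc2)cc1OCc1ccccc1 | intermediate
13 | methyl (2R)-3-[2,4-bis(benzyloxy)-6-(methoxymethoxy)phenyl]-2-(tert-butyldimethylsilyloxy)propanoate | COC(=O)[C@H](O[Si](C)(C)C(C)(C)C)Cc1c(OCOC)cc(OCc2ccccc2)cc1OCc1ccccc1 | intermediate
14 | (2R)-3-[2,4-bis(benzyloxy)-6-(methoxymethoxy)phenyl]-2-(tert-butyldimethylsilyloxy)-N-methoxy-N-methylpropanamide | CON(C)C(=O)[C@H](O[Si](C)(C)C(C)(C)C)Cc1c(OCOC)cc(OCc2ccccc2)cc1OCc1ccccc1 | intermediate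
15 | 2,2'-dilithio-4,4',5,5',6,6'-hexakis(benzyloxy)biphenyl | [Li]c1cc(OCc2ccccc2)c(OCc2ccccc2)c(OCc2ccccc2)c1-c1c([Li])cc(OCc2ccccc2)c(OCc2ccccc2)c1OCc1ccccc1 | intermediate (not isolated)
16 | dilithium bis(hemiaminal alkoxide) from 15 and two molecules of 14 (hemiaminal carbons unspecified) | c1(C(O[Li])(N(C)OC)[C@H](O[Si](C)(C)C(C)(C)C)Cc2c(OCOC)cc(OCc3ccccc3)cc2OCc2ccccc2)cc(OCc2ccccc2)c(OCc2ccccc2)c(OCc2ccccc2)c1-c1c(C(O[Li])(N(C)OC)[C@H](O[Si](C)(C)C(C)(C)C)Cc2c(OCOC)cc(OCc3ccccc3)cc2OCc2ccccc2)cc(OCc2ccccc2)c(OCc2ccccc2)c1OCc1ccccc1 | intermediate (not isolated)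
17 | (aR)-2,2'-bis{(2R)-3-[2,4-bis(benzyloxy)-6-(methoxymethoxy)phenyl]-2-(tert-butyldimethylsilyloxy)propanoyl}-4,4',5,5',6,6'-hexakis(benzyloxy)biphenyl | c1(C(=O)[C@H](O[Si](C)(C)C(C)(C)C)Cc2c(OCOC)cc(OCc3ccccc3)cc2OCc2ccccc2)cc(OCc2ccccc2)c(OCc2ccccc2)c(OCc2ccccc2)c1-c1c(C(=O)[C@H](O[Si](C)(C)C(C)(C)C)Cc2c(OCOC)cc(OCc3ccccc3)cc2OCc2ccccc2)cc(OCc2ccccc2)c(OCc2ccccc2)c1OCc1ccccc1 | intermediate
18 | (aR)-bis(phenol) diketone: 17 with both MOM groups replaced by H | c1(C(=O)[C@H](O[Si](C)(C)C(C)(C)C)Cc2c(O)cc(OCc3ccccc3)cc2OCc2ccccc2)cc(OCc2ccccc2)c(OCc2ccccc2)c(OCc2ccccc2)c1-c1c(C(=O)[C@H](O[Si](C)(C)C(C)(C)C)Cc2c(O)cc(OCc3ccccc3)cc2OCc2ccccc2)cc(OCc2ccccc2)c(OCc2ccccc2)c1OCc1ccccc1 | intermediate (not isolated)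
19 | (aR)-2,2'-bis[(3R)-5,7-bis(benzyloxy)-2-hydroxy-3-(tert-butyldimethylsilyloxy)chroman-2-yl]-4,4',5,5',6,6'-hexakis(benzyloxy)biphenyl (hemiketal carbons unspecified, in equilibrium with 18) | CC(C)(C)[Si](C)(C)O[C@@H]1Cc2c(OCc3ccccc3)cc(OCc3ccccc3)cc2OC1(O)c1cc(OCc2ccccc2)c(OCc2ccccc2)c(OCc2ccccc2)c1-c1c(C2(O)Oc3cc(OCc4ccccc4)cc(OCc4ccccc4)c3C[C@H]2O[Si](C)(C)C(C)(C)C)cc(OCc2ccccc2)c(OCc2ccccc2)c1OCc1ccccc1 | intermediate (not isolated)
20 | (aR)-2,2'-bis[(2R,3R)-5,7-bis(benzyloxy)-3-(tert-butyldimethylsilyloxy)chroman-2-yl]-4,4',5,5',6,6'-hexakis(benzyloxy)biphenyl | CC(C)(C)[Si](C)(C)O[C@@H]1Cc2c(OCc3ccccc3)cc(OCc3ccccc3)cc2O[C@@H]1c1cc(OCc2ccccc2)c(OCc2ccccc2)c(OCc2ccccc2)c1-c1c([C@H]2Oc3cc(OCc4ccccc4)cc(OCc4ccccc4)c3C[C@H]2O[Si](C)(C)C(C)(C)C)cc(OCc2ccccc2)c(OCc2ccccc2)c1OCc1ccccc1 | intermediate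
21 | (aR)-2,2'-bis[(2R,3R)-5,7-bis(benzyloxy)-3-hydroxychroman-2-yl]-4,4',5,5',6,6'-hexakis(benzyloxy)biphenyl | O[C@@H]1Cc2c(OCc3ccccc3)cc(OCc3ccccc3)cc2O[C@@H]1c1cc(OCc2ccccc2)c(OCc2ccccc2)c(OCc2ccccc2)c1-c1c([C@H]2Oc3cc(OCc4ccccc4)cc(OCc4ccccc4)c3C[C@H]2O)cc(OCc2ccccc2)c(OCc2ccccc2)c1OCc1ccccc1 | intermediate
22 | 3,4,5-tris(benzyloxy)benzoic acid | O=C(O)c1cc(OCc2ccccc2)c(OCc2ccccc2)c(OCc2ccccc2)c1 | starting material
23 | mono[3,4,5-tris(benzyloxy)benzoate] of 21 at one O3 (aR; 2R,3R in both units) | O=C(O[C@@H]1Cc2c(OCc3ccccc3)cc(OCc3ccccc3)cc2O[C@@H]1c1cc(OCc2ccccc2)c(OCc2ccccc2)c(OCc2ccccc2)c1-c1c([C@H]2Oc3cc(OCc4ccccc4)cc(OCc4ccccc4)c3C[C@H]2O)cc(OCc2ccccc2)c(OCc2ccccc2)c1OCc1ccccc1)c1cc(OCc2ccccc2)c(OCc2ccccc2)c(OCc2ccccc2)c1 | intermediate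
24 | theasinensin B (aR; 2R,3R in both units) | O=C(O[C@@H]1Cc2c(O)cc(O)cc2O[C@@H]1c1cc(O)c(O)c(O)c1-c1c([C@H]2Oc3cc(O)cc(O)c3C[C@H]2O)cc(O)c(O)c1O)c1cc(O)c(O)c(O)c1 | target

**Step count**

Total: 13 steps. Longest linear sequence: 10 steps (6 → 7 → 8 → 12 → 13 → 14 → 17 → 20 → 21 → 23 → 24; steps 4 to 13).

**Steps most likely to fail**

Step 9. The hindered 2-biaryllithium may act as a base toward the amide (α-deprotonation, or elimination across the N–O bond), or the second acylation may stall next to the first adduct. The fallback changes the oxidation level of the electrophile. Setting out from 14, reduction with i-Bu2AlH at −78 °C should give (2R)-3-[2,4-bis(benzyloxy)-6-(methoxymethoxy)phenyl]-2-(tert-butyldimethylsilyloxy)propanal F2. Dilithiobiphenyl 15, made from 5 as in step 9, would add to two molecules of this less hindered aldehyde, which cannot be attacked twice, to give the 2,2'-bis[(2R)-1-hydroxy-2-silyloxy-3-arylpropyl]biphenyl F3 as a mixture of carbinol epimers. Oxidation of both carbinols with Dess–Martin periodinane and separation of the atropisomers then returns to the route at 17.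

Step 10. The silyl ether may be lost before the reduction, the aryl ketone may be reduced in its open form (over-reduction to a methylene group), or hydride may add with poor facial selectivity. The fallback sets C2 by reagent control in the open chain and closes the ring by substitution. Setting out from 17, the MOM groups are removed with ZnBr2 and n-PrSH in CH2Cl2 to give 18 in equilibrium with 19, now isolated. Since substrate (Felkin–Anh) control would give the syn carbinol, a CBS reduction (BH3·SMe2 with the oxazaborolidine enantiomer that delivers the 1S alcohol) is used to reach the anti (1S,2R) bis(carbinol) bis(phenol) F4. Mitsunobu etherification (PPh3, DIAD) then forms O1–C2 with inversion in both halves and returns to the route at 20.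

Step 3. The ortho-bromo aryllithium may lose LiBr to an aryne before it is oxidised, or the copper-mediated dimerisation of so hindered an aryl group may give mainly reduced or chlorinated arene. The fallback makes the biaryl bond by Ullmann coupling. Setting out from 3, electrophilic iodination (N-iodosuccinimide, catalytic CF3CO2H, MeCN) at the only activated ring position should give 1-bromo-2-iodo-3,4,5-tris(benzyloxy)benzene F1. Heating two molecules of F1 with copper powder in DMF would couple selectively at the C–I bond and return to the route at 5.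

**Further compounds**

F1 | step 3 | 1-bromo-2-iodo-3,4,5-tris(benzyloxy)benzene | Brc1cc(OCc2ccccc2)c(OCc2ccccc2)c(OCc2ccccc2)c1I
F2 | step 9 | (2R)-3-[2,4-bis(benzyloxy)-6-(methoxymethoxy)phenyl]-2-(tert-butyldimethylsilyloxy)propanal | O=C[C@H](O[Si](C)(C)C(C)(C)C)Cc1c(OCOC)cc(OCc2ccccc2)cc1OCc1ccccc1
F3 | step 9 | 2,2'-bis{(2R)-3-[2,4-bis(benzyloxy)-6-(methoxymethoxy)phenyl]-1-hydroxy-2-(tert-butyldimethylsilyloxy)propyl}-4,4',5,5',6,6'-hexakis(benzyloxy)biphenyl (carbinol carbons unspecified) | c1(C(O)[C@H](O[Si](C)(C)C(C)(C)C)Cc2c(OCOC)cc(OCc3ccccc3)cc2OCc2ccccc2)cc(OCc2ccccc2)c(OCc2ccccc2)c(OCc2ccccc2)c1-c1c(C(O)[C@H](O[Si](C)(C)C(C)(C)C)Cc2c(OCOC)cc(OCc3ccccc3)cc2OCc2ccccc2)cc(OCc2ccccc2)c(OCc2ccccc2)c1OCc1ccccc1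
F4 | step 10 | (aR)-2,2'-bis{(1S,2R)-3-[2,4-bis(benzyloxy)-6-hydroxyphenyl]-1-hydroxy-2-(tert-butyldimethylsilyloxy)propyl}-4,4',5,5',6,6'-hexakis(benzyloxy)biphenyl | c1([C@H](O)[C@H](O[Si](C)(C)C(C)(C)C)Cc2c(O)cc(OCc3ccccc3)cc2OCc2ccccc2)cc(OCc2ccccc2)c(OCc2ccccc2)c(OCc2ccccc2)c1-c1c([C@H](O)[C@H](O[Si](C)(C)C(C)(C)C)Cc2c(O)cc(OCc3ccccc3)cc2OCc2ccccc2)cc(OCc2ccccc2)c(OCc2ccccc2)c1OCc1ccccc1
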